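Readings and results were computed with made-up constants; the scatter is artificial.

A small charge of substrate (35 mM, less than the reagent) leaves by two ways: with reagent to side product A, or, as the readings suggest, by a loss that needs no reagent.

| flask | substrate | reagent | temperature | remark | time |
|---|---|---|---|---|---|
| south-east | 35 mM | 87.5 mM | −35 °C | run made earlier |  |
| west | 49 mM | 87.5 mM | −20 °C | run made earlier |  |
| north | 77 mM | 87.5 mM | −35 °C | run made earlier |  |
| Sunday's | 35 mM | 87.5 mM | −20 °C | everything together at the start | 4.0 min |
| Wednesday's | 35 mM | 87.5 mM (fed, over 50 s) | −20 °C | all else is in the flask from the start; the feed brings no volume worth counting | 4.0 min |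
| Tuesday's | 35 mM | 87.5 mM |  | everything together at the start at −40 °C, warmed to −20 °C at 50 s | 4.0 min |
| Monday's | 35 mM (fed, over 50 s) | 87.5 mM | −20 °C | all else is in the flask from the start; the feed brings no volume worth counting | 4.0 min |
| Saturday's | 35 mM | 87.5 mM (fed, over 50 s) |  | the addition at −40 °C, then warmed to −20 °C; the feed brings no volume worth counting | 4.0 min |

| run | time / min | side product A / % | target / % |
|---|---|---|---|
| south-east | 0.500 | 96.5 | 0 |
| south-east | 2.00 | 96.7 | 0 |
| south-east | 3.00 | 96.5 | 0 |
| south-east | 4.00 | 97.2 | 0 |
| south-east | 6.00 | 96.9 | 0.7 |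
| south-east | 8.00 | 96.9 | 0.3 |
| west | 0.667 | 94.5 | 0.1 |
| west | 1.33 | 93.1 | 0.8 |
| west | 2.00 | 94.6 | 1.4 |
| west | 2.50 | 93.2 | 1.5 |
| west | 3.00 | 94.1 | 2.1 |
| west | 4.00 | 94.1 | 1.4 |
| north | 0.667 | 93.1 | 0.1 |
| north | 1.00 | 94.8 | 0.3 |
| north | 2.00 | 95.2 | 0.3 |
| north | 3.00 | 95.0 | 0.3 |
| north | 5.00 | 94.8 | 0 |
| north | 8.00 | 95.1 | 0.4 |

(each reading ± 0.3 percentage points)

- the numbers in the tables scatter by 0.3 percentage points (one standard deviation)

- the flask that comes out highest in amount of side product A, in percent of the substrate charged; "all alike" if 1.5 percentage points covers them all (Sunday's / Wednesday's / Tuesday's / Monday's / Saturday's / all alike)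
- amount of side product A at the end, in percent of the substrate charged, Sunday's
- amount of side product A at the end, in percent of the substrate charged, Wednesday's
- amount of side product A at the end, in percent of the substrate charged, Tuesday's
- amount of side product A at the end, in percent of the substrate charged, Monday's
- amount of side product A at the end, in percent of the substrate charged, Saturday's

Call the split concentration K the c_reagent at which the two ways take substrate equally (a selectivity factor with a unit). Since the first way scales with c_reagent, the substrate lost in a flask that holds its whole reagent from the start is K ln(c_reagent,start/c_reagent,end).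

The west run averages 93.9% side product A, so K is 3.98 mM at −20 °C. At −35 °C, the south-east run gives 2.30 mM and the last five north readings 2.14 mM, so cold scales K by 0.557.

This reckoning gives Sunday's 94.6%, and Monday's the same, since its reagent falls between the same limits. Tuesday's gets 96.9%, because the south-east plateau stands at 0.500 min, sooner than the warming. Wednesday's and Saturday's hold c_reagent low during the feed, so both should fall below Sunday's, Wednesday's lowest. The north run's first reading gives a time for this: 93.1% at 0.667 min lies 1.9 percentage points under its later mean, more than the scatter, so about 1.45 mM of substrate still waited there, against a final reagent excess of about 14.4 mM. Second-order decay then reads a rate constant of the first way near 3.86 L mol⁻¹ s⁻¹ at −35 °C, and with K times 0.557 the loss has a time of 117 s at that temperature. The feed lasts 0.427 of that time, so Wednesday's should lose many points, though this reckoning sets no figure on them.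

The forecast named Tuesday's, with 94.8% for Sunday's, 80% for Wednesday's, 97% for Tuesday's, 95.4% for Monday's and 87% for Saturday's, adding: “The size of that drop is poorly bounded because the rates are only lower limits.”

The flasks give 94.7%, 57.9%, 97.6%, 94.7% and 91.2% in that order, Tuesday's highest.

    intermediate B → target (k = 0.0947 s⁻¹, Ea = 62.0 kJ mol⁻¹)
    intermediate A → intermediate B (k = 0.00444 s⁻¹, Ea = 77.0 kJ mol⁻¹)
    substrate + reagent → side product A (k = 12.2 L mol⁻¹ s⁻¹, Ea = 43.0 kJ mol⁻¹)
    substrate → intermediate A (k = 0.0227 s⁻¹, Ea = 62.0 kJ mol⁻¹)
    substrate → side product B (k = 0.0245 s⁻¹, Ea = 64.0 kJ mol⁻¹)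
    substrate + target → side product C (k = 0.609 L mol⁻¹ s⁻¹, Ea = 49.0 kJ mol⁻¹)
    (constants at −20 °C)

Wednesday's ends at 57.9%. At 0.833 min it holds 0% substrate, with 76.8% of its reagent unbound. Read through K, that share matches a c_reagent of 5.48 mM while substrate was present, against Sunday's 55.1 mM mean over the first 50 s, ten times that value.

Tuesday's recipe with 88 mM substrate, at K times 0.557, loses 5.89 mM, which leaves 93.3% side product A. The computed flask gives 93.2%.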